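## Retrosynthetic overview

1. The strategy rests on the (Z)-C4(CH3)=C5 alkene that lies between the oxygen-bearing carbons C3 (acetate) and C6 (lactone oxygen): C3, C4, C5 and C6 are the four ring carbons of a 2,5-disubstituted 3-methylfuran, so the ten-membered ring is a furan bridged by C7–C8–C9–C10=C1–C2, in oxidised form.
2. Target ⇐ late acylations and lactone α-methylenation ⇐ double ketone reduction with closure of the C6 hydroxyl on C12 ⇐ ten-membered (4Z)-ene-3,6-dione ⇐ singlet-oxygen opening of the bridged furan.
3. Bridged furan ⇐ Nozaki–Hiyama–Kishi closure of C9–C10 ⇐ C6–C7 bond by copper-catalysed conjugate addition of the furan C6 metal to a glyceraldehyde-derived enoate, and C2–C3 bond by allylation of 2-lithio-3-methylfuran with the (Z)-3-iodobutenyl unit made from but-2-yn-1-ol.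
4. Ring order: furan ring (bought) → ten-membered carbocycle, formed as an oxygen-bridged bicycle (step 12) → oxygen bridge cut (step 14) → five-membered lactone (step 15). The oxirane is made on the side-chain acid (step 22) and attached in step 24.

Key step: step 14

Remark on labels: C1–C15 are the germacrane labels of the target (C1=C10 and C4=C5 alkenes, C3–OAc, C6–O lactone, C7, C8–OH, C9–O ester, C11=C13, C12 carbonyl, C14 on C10, C15 on C4).

Assumption: the ring closure of step 12 is taken to place the new C9 oxygen trans to the C8 silyloxy group on the ring (both pseudo-equatorial).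

## Route

Step 1
Reactants: 1 but-2-yn-1-ol
Product: 3 (2Z)-3-iodobut-2-en-1-ol, via cyclic alkenylaluminate 2 (not isolated)
Conditions: NaAlH2(OCH2CH2OMe)2, THF, 0 °C to rt; EtOAc; then N-iodosuccinimide, −78 to 0 °C
Reagents that add atoms: N-iodosuccinimide, O=C1CCC(=O)N1I
Why: Alkoxide-directed trans-hydroalumination of the propargylic alcohol puts aluminium on C3 inside a five-membered chelate (cis to the CH2O group), and iodinolysis of the C–Al bond with retention should give the (Z)-iodoalkene (hydroalumination–iodination).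

Step 2
Reactants: 3 (2Z)-3-iodobut-2-en-1-ol
Product: 4 (2Z)-1-bromo-3-iodobut-2-ene
Conditions: CBr4, PPh3, CH2Cl2, 0 °C
Reagents that add atoms: carbon tetrabromide, BrC(Br)(Br)Br
Why: Appel reaction of a primary allylic alcohol, which proceeds by SN2 displacement of the oxyphosphonium group and leaves the alkene geometry and the alkenyl iodide untouched.

Step 3
Reactants: 5 3-methylfuran
Product: 6 2-bromo-3-methylfuran
Conditions: N-bromosuccinimide, DMF, −10 to 0 °C, dark; used as a solution
Reagents that add atoms: N-bromosuccinimide, O=C1CCC(=O)N1Br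
Why: Electrophilic aromatic substitution goes to the α-carbon next to the methyl group (σ-complex stabilised by the ring oxygen and the methyl-bearing carbon), which fixes the regiochemistry that direct lithiation of 3-methylfuran would leave open.

Step 4
Reactants: 6 2-bromo-3-methylfuran; 4 (2Z)-1-bromo-3-iodobut-2-ene
Product: 8 2-[(2Z)-3-iodobut-2-en-1-yl]-3-methylfuran, via (3-methylfuran-2-yl)lithium 7 (not isolated)
Conditions: n-BuLi (1.0 equiv), THF, −78 °C; then 4, −78 to −20 °C
Reagents that add atoms: none
Why: Bromine–lithium exchange gives the 2-furyllithium regiospecifically and SN2 alkylation by the primary allylic bromide forms C2–C3; the alkenyl iodide should survive because all butyllithium is consumed first and the furyllithium is the more stabilised carbanion.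

Step 5
Reactants: 8 2-[(2Z)-3-iodobut-2-en-1-yl]-3-methylfuran
Product: 9 5-iodo-2-[(2Z)-3-iodobut-2-en-1-yl]-3-methylfuran
Conditions: N-iodosuccinimide, DMF, 0 °C, dark; used at once
Reagents that add atoms: N-iodosuccinimide, O=C1CCC(=O)N1I
Why: Electrophilic iodination at the only free α-carbon of the furan gives a handle for metalation under conditions that avoid the alkyllithium or amide bases an alkenyl iodide would not tolerate.

Step 6
Reactants: 10 (S)-2,2-dimethyl-1,3-dioxolane-4-carbaldehyde
Product: 11 methyl (2E)-3-[(4R)-2,2-dimethyl-1,3-dioxolan-4-yl]prop-2-enoate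
Conditions: (MeO)2P(O)CH2CO2Me, LiCl, DBU, MeCN, 0 °C to rt
Reagents that add atoms: trimethyl phosphonoacetate, COC(=O)CP(=O)(OC)OC
Why: Horner–Wadsworth–Emmons olefination under mild LiCl/amine conditions is E-selective and does not epimerise the α-alkoxy aldehyde (the descriptor changes from S to R only through the priority rules).

Step 7
Reactants: 11 methyl (2E)-3-[(4R)-2,2-dimethyl-1,3-dioxolan-4-yl]prop-2-enoate
Product: 12 methyl (2E,4R)-4,5-dihydroxypent-2-enoate
Conditions: AcOH/H2O (4:1), 40 °C
Reagents that add atoms: none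
Why: Acid-catalysed acetonide hydrolysis is done at the enoate stage, where the E alkene keeps the C8 hydroxyl away from the ester, so no lactone can form (after the conjugate addition the same diol would close on C12).

Step 8
Reactants: 12 methyl (2E,4R)-4,5-dihydroxypent-2-enoate
Product: 13 methyl (2E,4R)-4,5-bis[(tert-butyldimethylsilyl)oxy]pent-2-enoate
Conditions: t-BuMe2SiCl (2.5 equiv), imidazole, DMF, rt
Reagents that add atoms: tert-butyldimethylsilyl chloride, CC(C)(C)[Si](C)(C)Cl
Why: Standard silylation of both hydroxyls gives a primary and a secondary silyl ether that can later be told apart by their rates of cleavage.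

Step 9
Reactants: 9 5-iodo-2-[(2Z)-3-iodobut-2-en-1-yl]-3-methylfuran (1.5 equiv); 13 methyl (2E,4R)-4,5-bis[(tert-butyldimethylsilyl)oxy]pent-2-enoate
Product: 16 methyl (3R,4R)-4,5-bis[(tert-butyldimethylsilyl)oxy]-3-{5-[(2Z)-3-iodobut-2-en-1-yl]-4-methylfuran-2-yl}pentanoate, via furylmagnesium chloride 14 (not isolated), via silyl ketene acetal 15 (not isolated)
Conditions: 9, iPrMgCl·LiCl, THF, −40 to −20 °C; then CuBr·SMe2 (20 mol%), Me3SiCl, 13, −78 to −30 °C; aq. NH4Cl
Reagents that add atoms: none
Why: Iodine–magnesium exchange is much faster at the furyl iodide than at the alkenyl iodide, and the copper-catalysed, Me3SiCl-accelerated 1,4-addition of the furyl Grignard reagent forms C6–C7; C7 is set by Felkin–Anh-type attack anti to the allylic C8–O bond with the C8 hydrogen eclipsing the alkene, which should give the 7,8-anti (3R,4R) adduct.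

Step 10
Reactants: 16 the bis-silyl ether from step 9
Product: 17 methyl (3R,4R)-4-[(tert-butyldimethylsilyl)oxy]-5-hydroxy-3-{5-[(2Z)-3-iodobut-2-en-1-yl]-4-methylfuran-2-yl}pentanoate
Conditions: HF·pyridine, pyridine, THF, 0 °C
Reagents that add atoms: none
Why: Buffered fluoride cleaves the unhindered primary silyl ether much faster than the branched secondary one (selective desilylation), and the short cold reaction leaves little time for the freed hydroxyl to close on the ester.

Step 11
Reactants: 17 the primary alcohol from step 10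
Product: 18 methyl (3R,4R)-4-[(tert-butyldimethylsilyl)oxy]-3-{5-[(2Z)-3-iodobut-2-en-1-yl]-4-methylfuran-2-yl}-5-oxopentanoate
Conditions: Dess–Martin periodinane, NaHCO3, CH2Cl2, 0 °C to rt; used crude
Reagents that add atoms: none
Why: Buffered Dess–Martin oxidation gives the α-silyloxy aldehyde (C9) without epimerising C8 and without touching the furan or the alkenyl iodide.

Step 12
Reactants: 18 the iodoalkene aldehyde from step 11
Product: 20 furanophane alcohol methyl (7R,8R,9R)-8-[(tert-butyldimethylsilyl)oxy]-9-hydroxy-3,6-epoxy-13-norgermacra-1(10)Z,3,5-trien-12-oate, via alkenylchromium dichloride 19 (not isolated)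
Conditions: CrCl2 (10 equiv), NiCl2 (2 mol%), degassed DMSO/THF, 0.003 M, slow addition, rt
Reagents that add atoms: none
Why: Nozaki–Hiyama–Kishi reaction: zerovalent nickel inserts into the alkenyl C–I bond with retention of the Z geometry, transmetalation gives the alkenyl species of trivalent chromium 19, and its addition to the C9 aldehyde at high dilution closes the ten-membered carbocycle as the oxygen-bridged furanophane while tolerating ester and furan; C9 is set in the ring-closing transition state, which should place the chromium alkoxide and the C8 silyloxy group trans and pseudo-equatorial on the forming ring (9R).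

Step 13
Reactants: 20 the furanophane alcohol from step 12
Product: 21 methyl (7R,8R,9R)-8-[(tert-butyldimethylsilyl)oxy]-9-[(triethylsilyl)oxy]-3,6-epoxy-13-norgermacra-1(10)Z,3,5-trien-12-oate (3-methylfuran bridged at both α-carbons by C7–C8–C9–C10=C1–C2)
Conditions: Et3SiOTf, 2,6-lutidine, CH2Cl2, −78 °C
Reagents that add atoms: triethylsilyl trifluoromethanesulfonate, CC[Si](CC)(CC)OS(=O)(=O)C(F)(F)F
Why: Silylation under non-acidic, non-alkylating conditions protects C9–OH without generating benzyl-type cations that could attack the electron-rich bent furan, and gives a silyl group of intermediate lability between those used later at C3 and the one at C8.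

Step 14
Reactants: 21 the bridged furan from step 13
Product: 23 methyl (7R,8R,9R)-8-[(tert-butyldimethylsilyl)oxy]-9-[(triethylsilyl)oxy]-3,6-dioxo-13-norgermacra-1(10)Z,4Z-dien-12-oate, via bridged endoperoxide 22 (not isolated)
Conditions: O2, tetraphenylporphyrin (cat.), visible light, CH2Cl2, −78 °C; argon purge; then Me2S, −78 to 0 °C; used crude
Reagents that add atoms: dioxygen, O=O
Why: Singlet oxygen adds in a [4+2] cycloaddition across furan carbons C3 and C6 to give endoperoxide 22, and dimethyl sulfide attacks the O–O bond so that the 2,5-dioxygenated dihydrofuran collapses to the C3 and C6 carbonyls with loss of dimethyl sulfoxide. The closest known reaction type is the photooxygenation and reductive work-up of 2,5-dialkylfurans to (Z)-ene-1,4-diones, which has also been used on macrocyclic furans; a furan bridged by only six carbons is a more strained member of this class. No ring is closed: the oxygen bridge of the bicycle is cut and the ten-membered carbocycle is left. No stereocentre is formed; the C4=C5 alkene is Z because it was the C4–C5 bond of the furan and stays held in the ring, and C7, C8 and C9 are not touched. The step needs the furan to react in preference to the C1=C10 alkene, which the much higher rate of cycloaddition to a bent, strain-releasing furan over the ene reaction of a trisubstituted alkene should secure, and the neutral conditions at low temperature guard against epimerisation at C7 and β-elimination of the C8 silyloxy group in the enedione.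

Step 15
Reactants: 23 the (4Z)-ene-3,6-dione from step 14
Product: 25 (3S,6R)-3-hydroxy-8-[(tert-butyldimethylsilyl)oxy]-9-[(triethylsilyl)oxy]-13-norgermacra-1(10)Z,4Z-dien-12,6-olide (trans-fused five-membered lactone), via diol ester 24 (not isolated)
Conditions: (R)-2-methyl-CBS-oxazaborolidine (0.5 equiv), catecholborane, toluene/CH2Cl2, −78 °C; MeOH; then pyridinium p-toluenesulfonate (cat.), CH2Cl2, rt
Reagents that add atoms: none
Why: Corey–Bakshi–Shibata reduction: the (R)-oxazaborolidine binds each ketone with the alkenyl carbon as the large group, and since the sequence oxygen, alkenyl carbon, alkyl carbon, hydrogen has the same handedness at C3 and C6, one catalyst should give both the 3S and the 6R carbinol (held as borate esters, which cannot add to the second ketone); on acid catalysis only the C6 hydroxyl, γ to C12, closes to the trans-fused lactone, which also tells C6 from C3.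

Step 16
Reactants: 25 the hydroxy lactone from step 15
Product: 26 the C3 trimethylsilyl ether of 25
Conditions: Me3SiCl, imidazole, CH2Cl2, 0 °C; used crude
Reagents that add atoms: chlorotrimethylsilane, C[Si](C)(C)Cl
Why: Transient silylation masks the only free hydroxyl for the enolate chemistry with the most labile member of a graded silyl set (trimethylsilyl at C3, triethylsilyl at C9, tert-butyldimethylsilyl at C8).

Step 17
Reactants: 26 the C3 trimethylsilyl ether
Product: 28 11-(dimethylaminomethyl) lactone (C11 configuration not controlled and erased in step 18), via lithium lactone enolate 27 (not isolated)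
Conditions: LiN(iPr)2, THF, −78 °C; CH2=NMe2+ I−, −78 to 0 °C
Reagents that add atoms: N,N-dimethylmethyleneiminium iodide, C=[N+](C)C.[I-]
Why: Mannich reaction of the lactone enolate (first half of the Eschenmoser methylenation); C7 carries no leaving group, so the enolate has no elimination pathway, and silyl ethers are the only other functions present.

Step 18
Reactants: 28 the Mannich base from step 17
Product: 31 (3S)-3-hydroxy-8-[(tert-butyldimethylsilyl)oxy]-9-[(triethylsilyl)oxy]germacra-1(10)Z,4Z,11(13)-trien-12,6-olide, via trimethylammonium iodide 29 (not isolated), via silylated methylene lactone 30 (not isolated)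
Conditions: MeI, MeOH, rt; NaHCO3 (aq), CH2Cl2; then citric acid, MeOH, 0 °C
Reagents that add atoms: none
Why: Quaternisation and base-induced β-elimination of trimethylamine give the exocyclic C11=C13 alkene (second half of the Eschenmoser methylenation), and mild acidic methanolysis then cleaves only the trimethylsilyl ether at C3.

Step 19
Reactants: 31 the α-methylene lactone alcohol from step 18
Product: 32 the C3 acetate of 31
Conditions: Ac2O, pyridine, DMAP (cat.), CH2Cl2, 0 °C
Reagents that add atoms: acetic anhydride, CC(=O)OC(C)=O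
Why: Acylation of the only free hydroxyl with retention at C3; it is done after the enolate step because an acetate would not survive LiN(iPr)2.

Step 20
Reactants: 32 the C3 acetate
Product: 33 the C9 alcohol (3-acetate; 8-O-tert-butyldimethylsilyl; α-methylene lactone)
Conditions: pyridinium p-toluenesulfonate, MeOH/CH2Cl2, 0 °C to rt
Reagents that add atoms: none
Why: Acid-catalysed methanolysis removes the triethylsilyl ether far faster than the hindered tert-butyldimethylsilyl ether at C8 (selective desilylation) and spares the acetate and the methylene lactone.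

Step 21
Reactants: 34 angelic acid
Product: 35 (2Z)-2-methylbut-2-en-1-ol
Conditions: LiAlH4, Et2O, 0 °C to rt
Reagents that add atoms: none
Why: Hydride reduction of the carboxylic acid to the allylic alcohol, which does not isomerise the Z alkene.

Step 22
Reactants: 35 (2Z)-2-methylbut-2-en-1-ol
Product: 36 [(2S,3R)-2,3-dimethyloxiran-2-yl]methanol
Conditions: Ti(OiPr)4 (10 mol%), L-(+)-diethyl tartrate (12 mol%), t-BuOOH, 4 Å molecular sieves, CH2Cl2, −20 °C
Reagents that add atoms: tert-butyl hydroperoxide, CC(C)(C)OO
Why: Sharpless asymmetric epoxidation: the titanium–L-(+)-tartrate complex delivers oxygen to the face of the allylic alcohol that gives the (2S,3R)-epoxy alcohol (the same facial sense by which it turns (E)-hex-2-en-1-ol into the (2S,3S)-epoxide), and syn addition keeps the C3 methyl cis to the CH2OH group.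

Step 23
Reactants: 36 [(2S,3R)-2,3-dimethyloxiran-2-yl]methanol
Product: 37 (2R,3R)-2,3-dimethyloxirane-2-carboxylic acid
Conditions: RuCl3 (cat.), NaIO4, CCl4/MeCN/H2O, 0 °C to rt
Reagents that add atoms: water, O
Why: Ruthenium tetroxide-catalysed oxidation of the primary alcohol to the acid leaves the oxirane intact; the C2 descriptor changes from S to R only through the priority rules.

Step 24
Reactants: 33 the C9 alcohol from step 20; 37 (2R,3R)-2,3-dimethyloxirane-2-carboxylic acid
Product: 39 the 8-O-tert-butyldimethylsilyl ether of the target, via mixed trichlorobenzoic anhydride 38 (not isolated)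
Conditions: 37, 2,4,6-trichlorobenzoyl chloride, Et3N, toluene, rt; then 33, DMAP, toluene, rt to 40 °C
Reagents that add atoms: none
Why: Yamaguchi esterification: the mixed anhydride and DMAP transfer the hindered acyl group to the secondary allylic C9 hydroxyl, and the acid has a quaternary α-carbon, so it cannot epimerise.

Step 25
Reactants: 39 the silyl ether from step 24
Product: 40 the target, (3S,6R,7R,8R,9R)-3-acetoxy-8-hydroxy-9-{[(2R,3R)-2,3-dimethyloxiran-2-yl]carbonyloxy}germacra-1(10)Z,4Z,11(13)-trien-12,6-olide
Conditions: HF·pyridine, pyridine, THF, 0 °C to rt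
Reagents that add atoms: none
Why: Buffered fluoride desilylation frees C8–OH under non-basic conditions, so that the electron-poor oxirane, the two esters and the methylene lactone should survive and neither acyl migration nor relactonisation to C8 is promoted.

## Compound list

1 | but-2-yn-1-ol | CC#CCO | starting material
2 | cyclic sodium alkenylaluminate of 1 (not isolated) | CC1=CCO[Al-]1(OCCOC)OCCOC.[Na+] | intermediate
3 | (2Z)-3-iodobut-2-en-1-ol | OC/C=C(/C)I | intermediate
4 | (2Z)-1-bromo-3-iodobut-2-ene | BrC/C=C(/C)I | intermediate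
5 | 3-methylfuran | Cc1ccoc1 | starting material
6 | 2-bromo-3-methylfuran | Cc1ccoc1Br | intermediate
7 | (3-methylfuran-2-yl)lithium (not isolated) | Cc1ccoc1[Li] | intermediate
8 | 2-[(2Z)-3-iodobut-2-en-1-yl]-3-methylfuran | Cc1ccoc1C/C=C(/C)I | intermediate
9 | 5-iodo-2-[(2Z)-3-iodobut-2-en-1-yl]-3-methylfuran | Cc1cc(I)oc1C/C=C(/C)I | intermediate
10 | (S)-2,2-dimethyl-1,3-dioxolane-4-carbaldehyde | O=C[C@@H]1COC(C)(C)O1 | starting material
11 | methyl (2E)-3-[(4R)-2,2-dimethyl-1,3-dioxolan-4-yl]prop-2-enoate | COC(=O)/C=C/[C@@H]1COC(C)(C)O1 | intermediate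
12 | methyl (2E,4R)-4,5-dihydroxypent-2-enoate | COC(=O)/C=C/[C@@H](O)CO | intermediate
13 | methyl (2E,4R)-4,5-bis[(tert-butyldimethylsilyl)oxy]pent-2-enoate | COC(=O)/C=C/[C@@H](O[Si](C)(C)C(C)(C)C)CO[Si](C)(C)C(C)(C)C | intermediate
14 | {5-[(2Z)-3-iodobut-2-en-1-yl]-4-methylfuran-2-yl}magnesium chloride (not isolated) | Cc1cc([Mg]Cl)oc1C/C=C(/C)I | intermediate
15 | trimethylsilyl ketene acetal of 16 (not isolated; ketene acetal geometry not defined) | COC(O[Si](C)(C)C)=C[C@@H](c1cc(C)c(C/C=C(/C)I)o1)[C@@H](O[Si](C)(C)C(C)(C)C)CO[Si](C)(C)C(C)(C)C | intermediate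
16 | methyl (3R,4R)-4,5-bis[(tert-butyldimethylsilyl)oxy]-3-{5-[(2Z)-3-iodobut-2-en-1-yl]-4-methylfuran-2-yl}pentanoate | COC(=O)C[C@@H](c1cc(C)c(C/C=C(/C)I)o1)[C@@H](O[Si](C)(C)C(C)(C)C)CO[Si](C)(C)C(C)(C)C | intermediate
17 | methyl (3R,4R)-4-[(tert-butyldimethylsilyl)oxy]-5-hydroxy-3-{5-[(2Z)-3-iodobut-2-en-1-yl]-4-methylfuran-2-yl}pentanoate | COC(=O)C[C@@H](c1cc(C)c(C/C=C(/C)I)o1)[C@@H](O[Si](C)(C)C(C)(C)C)CO | intermediate
18 | methyl (3R,4R)-4-[(tert-butyldimethylsilyl)oxy]-3-{5-[(2Z)-3-iodobut-2-en-1-yl]-4-methylfuran-2-yl}-5-oxopentanoate | COC(=O)C[C@@H](c1cc(C)c(C/C=C(/C)I)o1)[C@@H](O[Si](C)(C)C(C)(C)C)C=O | intermediate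
19 | alkenylchromium dichloride derived from 18 (trivalent chromium; not isolated) | COC(=O)C[C@@H](c1cc(C)c(C/C=C(/C)[Cr](Cl)Cl)o1)[C@@H](O[Si](C)(C)C(C)(C)C)C=O | intermediate
20 | furanophane alcohol, methyl (7R,8R,9R)-8-[(tert-butyldimethylsilyl)oxy]-9-hydroxy-3,6-epoxy-13-norgermacra-1(10)Z,3,5-trien-12-oate | Cc1cc2oc1C/C=C(/C)[C@@H](O)[C@H](O[Si](C)(C)C(C)(C)C)[C@H]2CC(=O)OC | intermediate
21 | key-step precursor, 9-O-triethylsilyl ether of 20 (7R,8R,9R) | Cc1cc2oc1C/C=C(/C)[C@@H](O[Si](CC)(CC)CC)[C@H](O[Si](C)(C)C(C)(C)C)[C@H]2CC(=O)OC | intermediate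
22 | endoperoxide of 21 with the O–O bridge across C3 and C6 (not isolated; bridgehead configuration follows the face of addition, is not assigned and is erased in the same flask) | CC1=CC23OOC1(O2)C/C=C(/C)[C@@H](O[Si](CC)(CC)CC)[C@H](O[Si](C)(C)C(C)(C)C)[C@H]3CC(=O)OC | intermediate
23 | key-step product, methyl (7R,8R,9R)-8-[(tert-butyldimethylsilyl)oxy]-9-[(triethylsilyl)oxy]-3,6-dioxo-13-norgermacra-1(10)Z,4Z-dien-12-oate | O=C1/C=C(/C)C(=O)C/C=C(/C)[C@@H](O[Si](CC)(CC)CC)[C@H](O[Si](C)(C)C(C)(C)C)[C@H]1CC(=O)OC | intermediate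
24 | (3S,6R)-3,6-diol methyl ester (not isolated) | O[C@@H]1/C=C(/C)[C@@H](O)C/C=C(/C)[C@@H](O[Si](CC)(CC)CC)[C@H](O[Si](C)(C)C(C)(C)C)[C@H]1CC(=O)OC | intermediate
25 | (3S,6R)-3-hydroxy-8-[(tert-butyldimethylsilyl)oxy]-9-[(triethylsilyl)oxy]-13-norgermacra-1(10)Z,4Z-dien-12,6-olide (trans-fused lactone) | C1C(=O)O[C@@H]2/C=C(/C)[C@@H](O)C/C=C(/C)[C@@H](O[Si](CC)(CC)CC)[C@H](O[Si](C)(C)C(C)(C)C)[C@@H]12 | intermediate
26 | 3-O-trimethylsilyl ether of 25 | C1C(=O)O[C@@H]2/C=C(/C)[C@@H](O[Si](C)(C)C)C/C=C(/C)[C@@H](O[Si](CC)(CC)CC)[C@H](O[Si](C)(C)C(C)(C)C)[C@@H]12 | intermediate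
27 | lithium enolate of lactone 26 (not isolated) | C1=C(O[Li])O[C@@H]2/C=C(/C)[C@@H](O[Si](C)(C)C)C/C=C(/C)[C@@H](O[Si](CC)(CC)CC)[C@H](O[Si](C)(C)C(C)(C)C)[C@@H]12 | intermediate
28 | 11-(dimethylaminomethyl) lactone (C11 configuration not controlled) | CN(C)CC1C(=O)O[C@@H]2/C=C(/C)[C@@H](O[Si](C)(C)C)C/C=C(/C)[C@@H](O[Si](CC)(CC)CC)[C@H](O[Si](C)(C)C(C)(C)C)[C@@H]12 | intermediate
29 | trimethylammonium iodide of 28 (not isolated) | C[N+](C)(C)CC1C(=O)O[C@@H]2/C=C(/C)[C@@H](O[Si](C)(C)C)C/C=C(/C)[C@@H](O[Si](CC)(CC)CC)[C@H](O[Si](C)(C)C(C)(C)C)[C@@H]12.[I-] | intermediate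
30 | 3-O-trimethylsilyl α-methylene lactone (not isolated) | C=C1C(=O)O[C@@H]2/C=C(/C)[C@@H](O[Si](C)(C)C)C/C=C(/C)[C@@H](O[Si](CC)(CC)CC)[C@H](O[Si](C)(C)C(C)(C)C)[C@@H]12 | intermediate
31 | (3S)-3-hydroxy-8-[(tert-butyldimethylsilyl)oxy]-9-[(triethylsilyl)oxy]germacra-1(10)Z,4Z,11(13)-trien-12,6-olide | C=C1C(=O)O[C@@H]2/C=C(/C)[C@@H](O)C/C=C(/C)[C@@H](O[Si](CC)(CC)CC)[C@H](O[Si](C)(C)C(C)(C)C)[C@@H]12 | intermediate
32 | 3-acetate of 31 | C=C1C(=O)O[C@@H]2/C=C(/C)[C@@H](OC(C)=O)C/C=C(/C)[C@@H](O[Si](CC)(CC)CC)[C@H](O[Si](C)(C)C(C)(C)C)[C@@H]12 | intermediate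
33 | 3-acetoxy-9-hydroxy-8-[(tert-butyldimethylsilyl)oxy]germacra-1(10)Z,4Z,11(13)-trien-12,6-olide | C=C1C(=O)O[C@@H]2/C=C(/C)[C@@H](OC(C)=O)C/C=C(/C)[C@@H](O)[C@H](O[Si](C)(C)C(C)(C)C)[C@@H]12 | intermediate
34 | angelic acid | C/C=C(/C)C(=O)O | starting material
35 | (2Z)-2-methylbut-2-en-1-ol | C/C=C(/C)CO | intermediate
36 | [(2S,3R)-2,3-dimethyloxiran-2-yl]methanol | OC[C@]1(C)O[C@@H]1C | intermediate
37 | (2R,3R)-2,3-dimethyloxirane-2-carboxylic acid | OC(=O)[C@]1(C)O[C@@H]1C | intermediate
38 | mixed anhydride of 37 with 2,4,6-trichlorobenzoic acid (not isolated) | O=C(OC(=O)[C@]1(C)O[C@@H]1C)c1c(Cl)cc(Cl)cc1Cl | intermediate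
39 | 8-O-tert-butyldimethylsilyl ether of the target | C=C1C(=O)O[C@@H]2/C=C(/C)[C@@H](OC(C)=O)C/C=C(/C)[C@@H](OC(=O)[C@]3(C)O[C@@H]3C)[C@H](O[Si](C)(C)C(C)(C)C)[C@@H]12 | intermediate
40 | CNP0137407.10 | C=C1C(=O)O[C@@H]2/C=C(/C)[C@@H](OC(C)=O)C/C=C(/C)[C@@H](OC(=O)[C@]3(C)O[C@@H]3C)[C@H](O)[C@@H]12 | target

## Step count and risks

Total step count: 25.
Longest linear sequence: 18 steps (steps 1, 2, 4, 5, 9 to 20, 24, 25).

The three steps most likely to fail:

Step 12. The ring closure may show poor facial selectivity at the aldehyde carbon: the open-chain Felkin–Anh preference of an α-silyloxy aldehyde favours carbon attack anti to the C8–O bond, which leads to the 9-epimer, and only the constraints of the forming ring speak for the 9R alcohol.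

Step 15. The double reduction may show poor facial selectivity at C6: there the branched C7 competes with the alkenyl carbon for the role of the large group, and the Felkin–Anh bias of C7 directs hydride to the face that leads to the 6-epimer. The fallback corrects C6 by inversion during lactone formation. It sets out from 23: the same reduction gives the 6-epimeric diol ester F2, which closes to the cis-fused lactone F3. LiOH in THF/water opens F3 to the hydroxy acid F4, which is used at once after careful acidification at 0 °C. Mitsunobu lactonisation (PPh3, diisopropyl azodicarboxylate, toluene, high dilution, 0 °C) then closes the five-membered ring with inversion at C6, the only carbinol the internal carboxylate can reach, and the route is rejoined at 25.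

Step 14. The photooxygenation may suffer from competing ene oxidation of the C1=C10 alkene, or the strained endoperoxide may fragment or rearrange before it is reduced. The fallback opens the furan by electrophilic oxidation in two stages without an endoperoxide. It sets out from 21: N-bromosuccinimide and NaHCO3 in MeOH at −40 °C convert the furan into the bridged bis(methyl ketal) F1 (a 2,5-dimethoxy-2,5-dihydrofuran). Hydrolysis of F1 with pyridinium p-toluenesulfonate in wet acetone at 0 °C releases the (Z)-enedione, and the route is rejoined at 23.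

Further compounds
F1 | step 14 | bridged bis(methyl ketal) of 21 with methoxy groups at C3 and C6 (ketal configuration not defined) | CC1=CC2(OC)OC1(OC)C/C=C(/C)[C@@H](O[Si](CC)(CC)CC)[C@H](O[Si](C)(C)C(C)(C)C)[C@H]2CC(=O)OC
F2 | step 15 | 6-epimer of diol ester 24 (not isolated) | O[C@H]1/C=C(/C)[C@@H](O)C/C=C(/C)[C@@H](O[Si](CC)(CC)CC)[C@H](O[Si](C)(C)C(C)(C)C)[C@H]1CC(=O)OC
F3 | step 15 | cis-fused lactone, 6-epimer of 25 | C1C(=O)O[C@H]2/C=C(/C)[C@@H](O)C/C=C(/C)[C@@H](O[Si](CC)(CC)CC)[C@H](O[Si](C)(C)C(C)(C)C)[C@@H]12
F4 | step 15 | hydroxy acid from F3 | O[C@H]1/C=C(/C)[C@@H](O)C/C=C(/C)[C@@H](O[Si](CC)(CC)CC)[C@H](O[Si](C)(C)C(C)(C)C)[C@H]1CC(=O)O
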